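**Plan**
1. Retrosynthesis: remove the five benzyl ethers and the C4' O-methyl group, then cut C1'–C6' and C1'–C2' of ring B. This leaves 5,7-bis(benzyloxy)-2-methylchromone, whose CH3 becomes C1', and a 3-aryl-5-methoxy-4-pyranone, which supplies C2'–C6'.
2. Enabling feature: in ring B the C4' oxygen, the C5' methoxy group and the C3' aryl are arranged like C4=O, C5–OMe and C3–aryl of a 4-pyranone whose two alpha carbons (future C2' and C6') are CH. C1' is bonded to C2 of a chromone, so it can start as a vinylogously acidic methyl carbon.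
3. The C3'–C8'' bond is not made by arene–arene coupling. The pyranone is grown on a three-carbon chain placed at C8'' of apigenin by iodination, allylation, epoxide methanolysis, oxidation and double aminomethylenation with cyclisation.
4. Forward ring order: apigenin rings (purchased), then the 4-pyranone, then the second chromone (from 2,4,6-trihydroxyacetophenone and ethyl acetate), then ring B in the key step. O-methylation and hydrogenolysis follow.
5. Stereochemistry: the target has no stereocentre. The stereocentres of the epoxide, the carbinol and the pyran adduct are racemic and are erased later.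

Key step: step 10

Remark on the chemistry: the C3'–C8'' axis is treated as configurationally undefined, as in the structure to be made, so no axial control is planned.

**Step 1**
Reactants: 1 apigenin
Product: 2 apigenin tribenzyl ether (5,7-bis(benzyloxy)-2-[4-(benzyloxy)phenyl]-4H-chromen-4-one)
Conditions: BnBr (4 equiv), K2CO3 (5 equiv), DMF, 80 °C
Reagents that add atoms: benzyl bromide, BrCc1ccccc1
Why: Williamson etherification in which hot DMF and excess carbonate also alkylate the chelated 5-OH, giving ethers that should survive every later reagent and can be removed together at the end.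

**Step 2**
Reactants: 2 apigenin tribenzyl ether
Product: 3 5,7-bis(benzyloxy)-2-[4-(benzyloxy)phenyl]-8-iodo-4H-chromen-4-one
Conditions: NIS (1.05 equiv), CF3CO2H (0.3 equiv), CH2Cl2–MeCN, 0 °C → rt, dark
Reagents that add atoms: N-iodosuccinimide, O=C1CCC(=O)N1I
Why: Electrophilic aromatic iodination, where ring A is the most electron-rich ring of a 5,7-dialkoxyflavone and C8 (para to the 5-alkoxy group, less crowded than C6 between two benzyloxy groups) is the usual halogenation site.

**Step 3**
Reactants: 3 8-iodoflavone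
Product: 4 8-allyl-5,7-bis(benzyloxy)-2-[4-(benzyloxy)phenyl]-4H-chromen-4-one
Conditions: allylSnBu3 (1.3 equiv), Pd(PPh3)4 (5 mol%), DMF, 90 °C
Reagents that add atoms: allyltributylstannane, C=CC[Sn](CCCC)(CCCC)CCCC
Why: Stille coupling of an aryl iodide with an allylstannane under zerovalent palladium catalysis needs no base, so the flavone and the benzyl ethers should stay untouched.

**Step 4**
Reactants: 4 8-allylflavone
Product: 5 5,7-bis(benzyloxy)-2-[4-(benzyloxy)phenyl]-8-(oxiran-2-ylmethyl)-4H-chromen-4-one (racemic)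
Conditions: mCPBA (1.5 equiv), CH2Cl2, 0 °C → rt
Reagents that add atoms: 3-chloroperoxybenzoic acid, O=C(OO)c1cccc(Cl)c1
Why: Prilezhaev epoxidation of the only nucleophilic C=C (the flavone C2=C3 bond is an electron-poor vinylogous ester); the new stereocentre forms racemic and is erased in step 6.

**Step 5**
Reactants: 5 epoxide
Product: 6 5,7-bis(benzyloxy)-2-[4-(benzyloxy)phenyl]-8-(2-hydroxy-3-methoxypropyl)-4H-chromen-4-one (racemic)
Conditions: NaOMe (0.5 equiv), MeOH–THF 3:1, 60 °C
Reagents that add atoms: methanol, CO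
Why: Base-catalysed SN2 opening of a monosubstituted epoxide takes place at the terminal carbon, and fully etherified flavones are known to tolerate hot methoxide.

**Step 6**
Reactants: 6 methoxy alcohol
Product: 7 5,7-bis(benzyloxy)-2-[4-(benzyloxy)phenyl]-8-(3-methoxy-2-oxopropyl)-4H-chromen-4-one
Conditions: Dess–Martin periodinane (1.3 equiv), CH2Cl2, rt
Reagents that add atoms: none
Why: Dess–Martin oxidation of a secondary alcohol is neutral and mild, so the enolisable benzyl ketone and the benzyl ethers should be unaffected.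

**Step 7**
Reactants: 7 1-aryl-3-methoxypropan-2-one
Product: 9 5,7-bis(benzyloxy)-2-[4-(benzyloxy)phenyl]-8-(5-methoxy-4-oxo-4H-pyran-3-yl)-4H-chromen-4-one, via bis(enaminone) 8 (not isolated)
Conditions: Me2NCH(OMe)2 (10 equiv), DMF, 120 °C, MeOH distilled off; concentrate; AcOH–H2O 4:1, 70 °C
Reagents that add atoms: N,N-dimethylformamide dimethyl acetal, COC(OC)N(C)C; water, O
Why: Both alpha-methylene groups condense with the amide acetal, and hydrolysis of one enaminone to the enol followed by addition–elimination on the other closes the ring, which is the standard route from 1,3-disubstituted acetones to 3,5-disubstituted 4-pyranones; aqueous acetic acid should spare the 5-O-benzyl group.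

**Step 8**
Reactants: 10 2,4,6-trihydroxyacetophenone
Product: 11 1-[2,4-bis(benzyloxy)-6-hydroxyphenyl]ethan-1-one
Conditions: BnBr (2.1 equiv), K2CO3 (2.2 equiv), DMF, 60 °C
Reagents that add atoms: benzyl bromide, BrCc1ccccc1
Why: Williamson etherification that stops after two alkylations, because the last hydroxyl is locked in a hydrogen bond to the acetyl carbonyl.

**Step 9**
Reactants: 11 dibenzyl acetophenone
Product: 13 5,7-bis(benzyloxy)-2-methyl-4H-chromen-4-one, via 1,3-diketone 12 (not isolated)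
Conditions: NaH (4 equiv), EtOAc (5 equiv), THF, reflux; 1 M HCl quench; TsOH·H2O (10 mol%), toluene, 80 °C
Reagents that add atoms: ethyl acetate, CCOC(C)=O
Why: Crossed Claisen condensation of the acetophenone enolate with ethyl acetate and acid-catalysed cyclodehydration is the classical 2-methylchromone synthesis, and catalytic sulfonic acid is mild enough to keep the peri 5-O-benzyl ether.

**Step 10**
Reactants: 13 5,7-bis(benzyloxy)-2-methyl-4H-chromen-4-one; 9 3-aryl-5-methoxy-4-pyranone
Product: 19 5,7-bis(benzyloxy)-8-{5-[5,7-bis(benzyloxy)-4-oxo-4H-chromen-2-yl]-2-hydroxy-3-methoxyphenyl}-2-[4-(benzyloxy)phenyl]-4H-chromen-4-one (C4' phenol of the protected target), via lithium dienolate 14 (not isolated), via silyloxypyrylium triflate 15 (not isolated), via 2H-pyran adduct 16 (not isolated), via ring-opened dienal 17 (not isolated), via aryl silyl ether 18 (not isolated)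
Conditions: 13 (1.5 equiv), LiN(SiMe3)2, THF, −78 °C; add 9 pre-stirred with Me3SiOTf (1.2 equiv) in CH2Cl2 (0 °C), −78 → 0 °C; DBU, 0 °C → rt; 1 M HCl wash
Reagents that add atoms: none
Why: Proposed new method: O-silylation turns the weakly electrophilic pyranone 9 into the aromatic 4-silyloxypyrylium salt 15, the laterally deprotonated methylchromone 14 adds through its exocyclic carbon (future C1') to the free alpha-CH beside the methoxy group (C1'–C6'), and the 2H-pyran 16 opens electrocyclically to dienal 17, so the ring oxygen departs as a neutral aldehyde rather than as an unreactive beta-ketoaldehyde enolate. DBU then removes one of the doubly vinylogous C1' protons and the carbanion closes on the aldehyde in a 6-exo-trig aldol (C1'–C2'); loss of water aromatises to 18, and that water together with the acid wash strips the silyl group to give phenol 19, whose C4' oxygen is the former pyranone carbonyl oxygen. The closest known reaction types are the conversion of pyrylium salts into nitroarenes by nitromethane, carbanion-induced ring transformations of pyranones into arenes, the alpha-addition of silyl enol ethers to 4-silyloxy(benzo)pyrylium triflates and the Michael/retro-Michael/aldol benzannulation of activated chromones, but a 2-methylchromone as the one-carbon CH-acid has not been combined with a 3-aryl-5-alkoxy-4-pyranone as the five-carbon partner. No stereocentre survives (C6 of 16 is racemic and becomes sp2), and the alkene geometry of 17 is not critical because reversible deprotonation to the trienolate lets the chain bonds rotate into the cisoid array needed for closure. On the electrophile, silyl transfer among the carbonyl oxygens is reversible but only the pyrylium ring offers unsubstituted alpha carbons, C2'' of the flavone being blocked by its aryl group, and attack at either pyrylium alpha carbon leads to the same arene. On the nucleophile, reaction at the methyl carbon rather than C3 follows the normal lateral reactivity of 2-methyl-4-pyranone anions, and complete deprotonation at −78 °C before mixing should suppress self-condensation of 13.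

**Step 11**
Reactants: 19 C4' phenol
Product: 20 5,7-bis(benzyloxy)-8-{5-[5,7-bis(benzyloxy)-4-oxo-4H-chromen-2-yl]-2,3-dimethoxyphenyl}-2-[4-(benzyloxy)phenyl]-4H-chromen-4-one
Conditions: MeI (3 equiv), K2CO3 (2 equiv), DMF, 50 °C
Reagents that add atoms: iodomethane, CI
Why: Williamson methylation of the only free hydroxyl group, with the small electrophile and warm DMF compensating for the two ortho substituents.

**Step 12**
Reactants: 20 dimethyl ether pentabenzyl ether
Product: 21 5'-methoxybilobetin (8-[5-(5,7-dihydroxy-4-oxo-4H-chromen-2-yl)-2,3-dimethoxyphenyl]-5,7-dihydroxy-2-(4-hydroxyphenyl)-4H-chromen-4-one)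
Conditions: H2 (1 atm), 10% Pd/C, THF–MeOH, rt
Reagents that add atoms: none
Why: Catalytic hydrogenolysis cleaves aryl benzyl ethers at ambient pressure, while aryl methyl ethers and the conjugated flavone C2=C3 bonds normally persist if the reaction is stopped once hydrogen uptake ends.

**Compound list**
1 | apigenin | O=c1cc(-c2ccc(O)cc2)oc2cc(O)cc(O)c12 | starting material
2 | 5,7-bis(benzyloxy)-2-[4-(benzyloxy)phenyl]-4H-chromen-4-one | O=c1cc(-c2ccc(OCc3ccccc3)cc2)oc2cc(OCc3ccccc3)cc(OCc3ccccc3)c12 | intermediate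
3 | 5,7-bis(benzyloxy)-2-[4-(benzyloxy)phenyl]-8-iodo-4H-chromen-4-one | O=c1cc(-c2ccc(OCc3ccccc3)cc2)oc2c(I)c(OCc3ccccc3)cc(OCc3ccccc3)c12 | intermediate
4 | 8-allyl-5,7-bis(benzyloxy)-2-[4-(benzyloxy)phenyl]-4H-chromen-4-one | C=CCc1c(OCc2ccccc2)cc(OCc2ccccc2)c2c(=O)cc(-c3ccc(OCc4ccccc4)cc3)oc12 | intermediate
5 | 5,7-bis(benzyloxy)-2-[4-(benzyloxy)phenyl]-8-(oxiran-2-ylmethyl)-4H-chromen-4-one (racemic) | C1OC1Cc1c(OCc2ccccc2)cc(OCc2ccccc2)c2c(=O)cc(-c3ccc(OCc4ccccc4)cc3)oc12 | intermediate
6 | 5,7-bis(benzyloxy)-2-[4-(benzyloxy)phenyl]-8-(2-hydroxy-3-methoxypropyl)-4H-chromen-4-one (racemic) | COCC(O)Cc1c(OCc2ccccc2)cc(OCc2ccccc2)c2c(=O)cc(-c3ccc(OCc4ccccc4)cc3)oc12 | intermediate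
7 | 5,7-bis(benzyloxy)-2-[4-(benzyloxy)phenyl]-8-(3-methoxy-2-oxopropyl)-4H-chromen-4-one | COCC(=O)Cc1c(OCc2ccccc2)cc(OCc2ccccc2)c2c(=O)cc(-c3ccc(OCc4ccccc4)cc3)oc12 | intermediate
8 | 8-[1,5-bis(dimethylamino)-4-methoxy-3-oxopenta-1,4-dien-2-yl]-5,7-bis(benzyloxy)-2-[4-(benzyloxy)phenyl]-4H-chromen-4-one (alkene geometry not fixed) | CN(C)C=C(OC)C(=O)C(=CN(C)C)c1c(OCc2ccccc2)cc(OCc2ccccc2)c2c(=O)cc(-c3ccc(OCc4ccccc4)cc3)oc12 | intermediate
9 | 5,7-bis(benzyloxy)-2-[4-(benzyloxy)phenyl]-8-(5-methoxy-4-oxo-4H-pyran-3-yl)-4H-chromen-4-one | COc1cocc(-c2c(OCc3ccccc3)cc(OCc3ccccc3)c3c(=O)cc(-c4ccc(OCc5ccccc5)cc4)oc23)c1=O | intermediate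
10 | 2,4,6-trihydroxyacetophenone | CC(=O)c1c(O)cc(O)cc1O | starting material
11 | 1-[2,4-bis(benzyloxy)-6-hydroxyphenyl]ethan-1-one | CC(=O)c1c(O)cc(OCc2ccccc2)cc1OCc1ccccc1 | intermediate
12 | 1-[2,4-bis(benzyloxy)-6-hydroxyphenyl]butane-1,3-dione | CC(=O)CC(=O)c1c(O)cc(OCc2ccccc2)cc1OCc1ccccc1 | intermediate
13 | 5,7-bis(benzyloxy)-2-methyl-4H-chromen-4-one | Cc1cc(=O)c2c(OCc3ccccc3)cc(OCc3ccccc3)cc2o1 | intermediate
14 | lithium 5,7-bis(benzyloxy)-2-methylidene-2H-chromen-4-olate | [Li+].C=C1C=C([O-])c2c(OCc3ccccc3)cc(OCc3ccccc3)cc2O1 | intermediate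
15 | 3-(tribenzylapigenin-8-yl)-5-methoxy-4-(trimethylsilyloxy)pyrylium trifluoromethanesulfonate | COc1c[o+]cc(-c2c(OCc3ccccc3)cc(OCc3ccccc3)c3c(=O)cc(-c4ccc(OCc5ccccc5)cc4)oc23)c1O[Si](C)(C)C.[O-]S(=O)(=O)C(F)(F)F | intermediate
16 | 2H-pyran adduct: 2-[(5,7-bis(benzyloxy)-4-oxochromen-2-yl)methyl]-3-methoxy-4-(trimethylsilyloxy)-5-(tribenzylapigenin-8-yl)-2H-pyran (racemic; drawn for attack beside the methoxy group) | COC1=C(O[Si](C)(C)C)C(c2c(OCc3ccccc3)cc(OCc3ccccc3)c3c(=O)cc(-c4ccc(OCc5ccccc5)cc4)oc23)=COC1Cc1cc(=O)c2c(OCc3ccccc3)cc(OCc3ccccc3)cc2o1 | intermediate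
17 | ring-opened dienal: 6-(5,7-bis(benzyloxy)-4-oxochromen-2-yl)-4-methoxy-2-(tribenzylapigenin-8-yl)-3-(trimethylsilyloxy)hexa-2,4-dienal (alkene geometry mobile, not specified) | O=CC(c1c(OCc2ccccc2)cc(OCc2ccccc2)c2c(=O)cc(-c3ccc(OCc4ccccc4)cc3)oc12)=C(O[Si](C)(C)C)C(OC)=CCc1cc(=O)c2c(OCc3ccccc3)cc(OCc3ccccc3)cc2o1 | intermediate
18 | C4' O-trimethylsilyl ether of 19 | COc1cc(-c2cc(=O)c3c(OCc4ccccc4)cc(OCc4ccccc4)cc3o2)cc(-c2c(OCc3ccccc3)cc(OCc3ccccc3)c3c(=O)cc(-c4ccc(OCc5ccccc5)cc4)oc23)c1O[Si](C)(C)C | intermediate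
19 | 4'-hydroxy-5'-methoxy biflavone pentabenzyl ether | COc1cc(-c2cc(=O)c3c(OCc4ccccc4)cc(OCc4ccccc4)cc3o2)cc(-c2c(OCc3ccccc3)cc(OCc3ccccc3)c3c(=O)cc(-c4ccc(OCc5ccccc5)cc4)oc23)c1O | intermediate
20 | 4',5'-dimethoxy biflavone pentabenzyl ether | COc1cc(-c2cc(=O)c3c(OCc4ccccc4)cc(OCc4ccccc4)cc3o2)cc(-c2c(OCc3ccccc3)cc(OCc3ccccc3)c3c(=O)cc(-c4ccc(OCc5ccccc5)cc4)oc23)c1OC | intermediate
21 | 5'-methoxybilobetin | COc1cc(-c2cc(=O)c3c(O)cc(O)cc3o2)cc(-c2c(O)cc(O)c3c(=O)cc(-c4ccc(O)cc4)oc23)c1OC | target

**Totals**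
Total step count: 12. Longest linear sequence: 10 (steps 1–7, then 10–12). Steps 8 and 9 form the convergent branch.

**Steps most likely to fail**

Step 10. Several processes could divert the addition: electron transfer to the pyrylium ion, attack of the dienolate through oxygen or C3, or attack on the silylated flavone. The opened chain may also hydrolyse or oligomerise faster than it closes.

The fallback uses known chemistry. It takes ring B from an intact arene and makes the C3'–C8'' bond by Suzuki–Miyaura coupling, setting out from 11 and 3.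
- Claisen–Schmidt condensation of 11 with commercial 3-iodo-4,5-dimethoxybenzaldehyde (KOH, EtOH, rt) should give the chalcone (E)-1-[2,4-bis(benzyloxy)-6-hydroxyphenyl]-3-(3-iodo-4,5-dimethoxyphenyl)prop-2-en-1-one F1.
- Oxidative cyclisation (catalytic I2, DMSO, 120 °C) should give 5,7-bis(benzyloxy)-2-(3-iodo-4,5-dimethoxyphenyl)-4H-chromen-4-one F2.
- Miyaura borylation (B2pin2, Pd(dppf)Cl2, KOAc, dioxane, 90 °C) should give the pinacol boronate 5,7-bis(benzyloxy)-2-[3,4-dimethoxy-5-(4,4,5,5-tetramethyl-1,3,2-dioxaborolan-2-yl)phenyl]-4H-chromen-4-one F3.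
- Coupling of the boronate with 3 (Pd(PPh3)4, K2CO3, DMF–H2O, 90 °C) comes back to the route at 20.

Step 7. The second condensation, at the crowded benzylic methylene beside the di-ortho-substituted ring A, may stall. Hydrolysis would then return partly formylated ketone instead of closing the ring.

The fallback attaches a finished pyranone by cross-coupling, setting out from 3.
- Miyaura borylation (B2pin2, Pd(dppf)Cl2, KOAc, dioxane) should give 5,7-bis(benzyloxy)-2-[4-(benzyloxy)phenyl]-8-(4,4,5,5-tetramethyl-1,3,2-dioxaborolan-2-yl)-4H-chromen-4-one F4.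
- Separately, commercial 3-hydroxy-4H-pyran-4-one is methylated (MeI, K2CO3, acetone) to 3-methoxy-4H-pyran-4-one F5.
- Iodination at the only free enone alpha carbon (I2, pyridine–CHCl3) should give 3-iodo-5-methoxy-4H-pyran-4-one F6.
- Anhydrous Suzuki–Miyaura coupling of the two partners (Pd(OAc)2, SPhos, K3PO4, toluene, 80 °C), modelled on the isoflavone synthesis from 3-iodochromones, comes back at 9.

Step 5. If the epoxide opens slowly, methoxide has time to attack C2'' of the flavone. The liberated phenoxide, which sits ortho to the side chain, could then capture the epoxide intramolecularly.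

The fallback reaches the ketone without base and without an alcohol stage, setting out from 3.
- Suzuki–Miyaura coupling with commercial (E)-3-methoxyprop-1-enylboronic acid pinacol ester (Pd(dppf)Cl2, K2CO3, dioxane–H2O, 80 °C) should give 5,7-bis(benzyloxy)-2-[4-(benzyloxy)phenyl]-8-[(E)-3-methoxyprop-1-enyl]-4H-chromen-4-one F7.
- Epoxidation (mCPBA, CH2Cl2, 0 °C) should give the racemic trans epoxide 5,7-bis(benzyloxy)-2-[4-(benzyloxy)phenyl]-8-[3-(methoxymethyl)oxiran-2-yl]-4H-chromen-4-one F8.
- Meinwald rearrangement (catalytic InCl3, THF, rt) proceeds by benzylic C–O cleavage and a 1,2-hydride shift, and comes back at 7.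

**Further compounds**
F1 | step 10 | (E)-1-[2,4-bis(benzyloxy)-6-hydroxyphenyl]-3-(3-iodo-4,5-dimethoxyphenyl)prop-2-en-1-one | COc1cc(/C=C/C(=O)c2c(O)cc(OCc3ccccc3)cc2OCc2ccccc2)cc(I)c1OC
F2 | step 10 | 5,7-bis(benzyloxy)-2-(3-iodo-4,5-dimethoxyphenyl)-4H-chromen-4-one | COc1cc(-c2cc(=O)c3c(OCc4ccccc4)cc(OCc4ccccc4)cc3o2)cc(I)c1OC
F3 | step 10 | 5,7-bis(benzyloxy)-2-[3,4-dimethoxy-5-(4,4,5,5-tetramethyl-1,3,2-dioxaborolan-2-yl)phenyl]-4H-chromen-4-one | COc1cc(-c2cc(=O)c3c(OCc4ccccc4)cc(OCc4ccccc4)cc3o2)cc(B2OC(C)(C)C(C)(C)O2)c1OC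
F4 | step 7 | 5,7-bis(benzyloxy)-2-[4-(benzyloxy)phenyl]-8-(4,4,5,5-tetramethyl-1,3,2-dioxaborolan-2-yl)-4H-chromen-4-one | CC1(C)OB(c2c(OCc3ccccc3)cc(OCc3ccccc3)c3c(=O)cc(-c4ccc(OCc5ccccc5)cc4)oc23)OC1(C)C
F5 | step 7 | 3-methoxy-4H-pyran-4-one | COc1coccc1=O
F6 | step 7 | 3-iodo-5-methoxy-4H-pyran-4-one | COc1cocc(I)c1=O
F7 | step 5 | 5,7-bis(benzyloxy)-2-[4-(benzyloxy)phenyl]-8-[(E)-3-methoxyprop-1-enyl]-4H-chromen-4-one | COC/C=C/c1c(OCc2ccccc2)cc(OCc2ccccc2)c2c(=O)cc(-c3ccc(OCc4ccccc4)cc3)oc12
F8 | step 5 | 5,7-bis(benzyloxy)-2-[4-(benzyloxy)phenyl]-8-[trans-3-(methoxymethyl)oxiran-2-yl]-4H-chromen-4-one (racemic, one enantiomer drawn) | COC[C@H]1O[C@@H]1c2c(OCc3ccccc3)cc(OCc3ccccc3)c3c(=O)cc(-c4ccc(OCc5ccccc5)cc4)oc23
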